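## Retrosynthetic overview
1. The last bond made is C3–CH2(guaiacyl). The enediol bis-silyl ether of the lactone adds 1,6 to the guaiacyl para-quinone methide obtained by dehydrogenating creosol. Attack is anti to the C4 side chain and sets C3.
2. The C3–O bond comes from enolate hydroxylation of the (R)-β-(arylmethyl)butyrolactone.
3. The lactone ring comes from an enantioselective Baeyer–Villiger ring expansion (four- to five-membered, C-to-O 1,2-shift) of a prochiral 3-(arylmethyl)cyclobutanone. This sets C4.
4. The cyclobutanone side chain comes from a Negishi sp3–sp2 coupling of 3-(bromomethyl)cyclobutanone with silylated 4-chloro-2,6-dimethoxyphenol.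
5. The arenes come from ortho-bromination and copper-catalysed methoxylation of 4-chlorophenol and p-cresol. Both benzene rings and the four-membered ring are bought, so the lactone is the only ring formed.

For the N,N′-dioxide ligand of step 5, the enantiomer that gives the R lactone 9 is meant. The rotation of 9 shows the sense of induction, and either hand of the ligand can be made from pipecolic acid.

## Route

Step 1
Reactants: 1 4-chlorophenol
Product: 2 2,6-dibromo-4-chlorophenol
Conditions: Br2 (2.1 equiv), AcOH, rt
Reagents that add atoms: bromine, BrBr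
Why: Electrophilic aromatic bromination, in which the free OH activates its two ortho positions and the para position is blocked by chlorine, so 2 is the only dibromide.

Step 2
Reactants: 2 2,6-dibromo-4-chlorophenol
Product: 3 4-chloro-2,6-dimethoxyphenol
Conditions: NaOMe (6 equiv, in MeOH), CuI (10 mol%), DMF, 110 °C; aq HCl work-up
Reagents that add atoms: sodium methoxide, [Na+].[O-]C
Why: Ullmann-type copper-catalysed methoxylation of an ortho-bromophenolate, as run on scale for 2,6-dibromo-4-methylphenol, and C–Br reacts far faster than C–Cl, so the chloride needed in step 4 is kept.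

Step 3
Reactants: 3 4-chloro-2,6-dimethoxyphenol
Product: 4 tert-butyl(4-chloro-2,6-dimethoxyphenoxy)dimethylsilane
Conditions: TBSCl, imidazole, DMF, rt
Reagents that add atoms: tert-butyldimethylsilyl chloride, CC(C)(C)[Si](C)(C)Cl
Why: Standard imidazole-promoted O-silylation, whose silyl ether keeps the phenol from protonating the zinc reagent and from peracid oxidation, stands amide bases at low temperature and falls off with fluoride in step 9.

Step 4
Reactants: 5 3-(bromomethyl)cyclobutan-1-one; 4 tert-butyl(4-chloro-2,6-dimethoxyphenoxy)dimethylsilane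
Product: 7 3-{[4-(tert-butyldimethylsilyloxy)-3,5-dimethoxyphenyl]methyl}cyclobutan-1-one, via (3-oxocyclobutyl)methylzinc bromide 6 (not isolated)
Conditions: 5, Zn dust, LiCl, THF, 40 °C; then 4, Pd(OAc)2 (2 mol%), RuPhos (4 mol%), THF, 60 °C
Reagents that add atoms: none
Why: Negishi cross-coupling, in which LiCl-assisted zinc insertion into the primary bromide leaves the ketone alone and the bulky electron-rich biarylphosphine lets zerovalent palladium insert into the aryl chloride and eliminate reductively faster than beta-hydride or beta-carbon elimination.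

Step 5
Reactants: 7 3-{[4-(tert-butyldimethylsilyloxy)-3,5-dimethoxyphenyl]methyl}cyclobutan-1-one
Product: 9 (4R)-4-{[4-(tert-butyldimethylsilyloxy)-3,5-dimethoxyphenyl]methyl}oxolan-2-one, via Criegee peroxyester adduct 8 (not isolated)
Conditions: Sc(OTf)3 (5 mol%), C2-symmetric 1,1′-(propane-1,3-diyl)bis{2-[(2,6-diisopropylphenyl)carbamoyl]piperidine 1-oxide} (5.5 mol%, enantiomer giving (R)-9), mCPBA (1.2 equiv), EtOAc, −20 °C
Reagents that add atoms: 3-chloroperoxybenzoic acid, OOC(=O)c1cccc(Cl)c1
Why: Catalytic enantioselective Baeyer–Villiger oxidation, in which the peracid adds to the strained ketone to give 8 and the chiral trivalent scandium complex places only one of the two enantiotopic ring CH2 groups antiperiplanar to the O–O bond, so its 1,2-shift from C to O expands the four-membered ring to the lactone and fixes C4 as R (about 90% ee expected, raised by crystallising 11).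

Step 6
Reactants: 9 (4R)-4-{[4-(tert-butyldimethylsilyloxy)-3,5-dimethoxyphenyl]methyl}oxolan-2-one
Product: 11 (3R,4S)-3-hydroxy-4-{[4-(tert-butyldimethylsilyloxy)-3,5-dimethoxyphenyl]methyl}oxolan-2-one, via potassium enolate of the lactone 10 (not isolated)
Conditions: KN(SiMe3)2 (1.15 equiv), THF, −78 °C; 2-(benzenesulfonyl)-3-phenyloxaziridine (1.3 equiv), −78 °C; AcOH quench
Reagents that add atoms: 2-(benzenesulfonyl)-3-phenyloxaziridine, O=S(=O)(N1OC1c1ccccc1)c1ccccc1
Why: Davis hydroxylation of a lactone enolate, with oxygen delivered anti to the C4 side chain (trans product), although this centre is flattened again in step 9 so its ratio does not matter.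

Step 7
Reactants: 12 4-methylphenol (p-cresol)
Product: 13 2-bromo-4-methylphenol
Conditions: Br2 (1.0 equiv), CH2Cl2, 0 °C
Reagents that add atoms: bromine, BrBr
Why: Electrophilic aromatic bromination with one equivalent at low temperature stops at the ortho-monobromide because the para position carries the methyl group.

Step 8
Reactants: 13 2-bromo-4-methylphenol
Product: 14 2-methoxy-4-methylphenol (creosol)
Conditions: NaOMe (3 equiv, in MeOH), CuI (10 mol%), DMF, 110 °C; aq HCl work-up
Reagents that add atoms: sodium methoxide, [Na+].[O-]C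
Why: Ullmann-type copper-catalysed methoxylation of an ortho-bromophenolate, the same reliable exchange as in step 2.

Step 9
Reactants: 11 (3R,4S)-3-hydroxy-4-{[4-(tert-butyldimethylsilyloxy)-3,5-dimethoxyphenyl]methyl}oxolan-2-one; 14 2-methoxy-4-methylphenol
Product: 18 (3S,4S)-3-hydroxy-4-[(4-hydroxy-3,5-dimethoxyphenyl)methyl]-3-[(4-hydroxy-3-methoxyphenyl)methyl]oxolan-2-one (target), via guaiacyl para-quinone methide 15 (not isolated), via enediol bis-silyl ether 16 (not isolated), via trisilylated adduct 17 (not isolated)
Conditions: flask A: 11, LiN(SiMe3)2 (2.3 equiv), TMSCl (2.6 equiv), THF, −78 to 0 °C; flask B: 14 (2 equiv), Ag2O (4 equiv), Na2SO4, CH2Cl2 (0.05 M), 0 °C, 20 min, filtered into A at −78 °C, then to −20 °C; AcOH, Bu4NF, 0 °C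
Reagents that add atoms: none
Why: Proposed new method: a dehydrogenative Mukaiyama-type 1,6-addition in which Ag2O takes two hydrogens from the para-cresol 14 to give the delta-unsubstituted quinone methide 15, the very electron-rich tetrasubstituted alkene of 16 (made as glycolate-derived poly(silyloxy)alkenes are) attacks the exocyclic CH2 from the face opposite the C4 side chain, aromatisation drives C–C bond formation and the silyl group passes from the oxocarbenium ion to the new phenoxide to give 17, so the guaiacylmethyl group ends trans to the C4 substituent and the oxygen cis (3S), and buffered fluoride then strips all three silyl groups; the closest known reaction types are the 1,6-conjugate addition of enolates and silyl ketene acetals to stabilised delta-aryl-2,6-di-tert-butyl para-quinone methides and the trans-selective benzylation of alpha-hydroxy-beta-benzyl lactone dianions with benzyl bromides, neither shown so far with an enediol bis-silyl ether, with an unstabilised quinone methide taken straight from a cresol, or for a fully substituted carbinol centre.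

## Compound list
1 | 4-chlorophenol | Oc1ccc(Cl)cc1 | starting material
2 | 2,6-dibromo-4-chlorophenol | Oc1c(Br)cc(Cl)cc1Br | intermediate
3 | 4-chloro-2,6-dimethoxyphenol | COc1cc(Cl)cc(OC)c1O | intermediate
4 | tert-butyl(4-chloro-2,6-dimethoxyphenoxy)dimethylsilane | COc1cc(Cl)cc(OC)c1O[Si](C)(C)C(C)(C)C | intermediate
5 | 3-(bromomethyl)cyclobutan-1-one | O=C1CC(CBr)C1 | starting material
6 | (3-oxocyclobutyl)methylzinc bromide | O=C1CC(C[Zn]Br)C1 | intermediate
7 | 3-{[4-(tert-butyldimethylsilyloxy)-3,5-dimethoxyphenyl]methyl}cyclobutan-1-one (prochiral) | COc1cc(CC2CC(=O)C2)cc(OC)c1O[Si](C)(C)C(C)(C)C | intermediate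
8 | Criegee adduct, 1-hydroxy-3-(arylmethyl)cyclobutyl 3-chloroperoxybenzoate (relative configuration on the ring left open) | OC1(OOC(=O)c2cccc(Cl)c2)CC(Cc2cc(OC)c(O[Si](C)(C)C(C)(C)C)c(OC)c2)C1 | intermediate
9 | (4R)-4-{[4-(tert-butyldimethylsilyloxy)-3,5-dimethoxyphenyl]methyl}oxolan-2-one | O=C1C[C@@H](Cc2cc(OC)c(O[Si](C)(C)C(C)(C)C)c(OC)c2)CO1 | intermediate
10 | potassium (4R)-4-(arylmethyl)-4,5-dihydrofuran-2-olate, the enolate of 9 | [K+].[O-]C1=C[C@@H](Cc2cc(OC)c(O[Si](C)(C)C(C)(C)C)c(OC)c2)CO1 | intermediate
11 | (3R,4S)-3-hydroxy-4-{[4-(tert-butyldimethylsilyloxy)-3,5-dimethoxyphenyl]methyl}oxolan-2-one (OH trans to the side chain) | O[C@H]1C(=O)OC[C@@H]1Cc1cc(OC)c(O[Si](C)(C)C(C)(C)C)c(OC)c1 | intermediate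
12 | 4-methylphenol (p-cresol) | Cc1ccc(O)cc1 | starting material
13 | 2-bromo-4-methylphenol | Cc1ccc(O)c(Br)c1 | intermediate
14 | 2-methoxy-4-methylphenol (creosol) | COc1cc(C)ccc1O | intermediate
15 | 2-methoxy-4-methylidenecyclohexa-2,5-dien-1-one | COC1=CC(=C)C=CC1=O | intermediate
16 | (4S)-4-{[4-(tert-butyldimethylsilyloxy)-3,5-dimethoxyphenyl]methyl}-2,3-bis(trimethylsilyloxy)-4,5-dihydrofuran | C[Si](C)(C)OC1=C(O[Si](C)(C)C)[C@@H](Cc2cc(OC)c(O[Si](C)(C)C(C)(C)C)c(OC)c2)CO1 | intermediate
17 | (3S,4S)-4-{[4-(tert-butyldimethylsilyloxy)-3,5-dimethoxyphenyl]methyl}-3-{[3-methoxy-4-(trimethylsilyloxy)phenyl]methyl}-3-(trimethylsilyloxy)oxolan-2-one | COc1cc(C[C@@]2(O[Si](C)(C)C)C(=O)OC[C@@H]2Cc2cc(OC)c(O[Si](C)(C)C(C)(C)C)c(OC)c2)ccc1O[Si](C)(C)C | intermediate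
18 | (3S,4S)-3-hydroxy-4-[(4-hydroxy-3,5-dimethoxyphenyl)methyl]-3-[(4-hydroxy-3-methoxyphenyl)methyl]oxolan-2-one (two arylmethyl groups trans, OH cis to the C4 side chain) | COc1cc(C[C@@]2(O)C(=O)OC[C@@H]2Cc2cc(OC)c(O)c(OC)c2)ccc1O | target

## Step count and risks
Total step count: 9.
Longest linear sequence: 7 steps (1, 2, 3, 4, 5, 6, 9).

**Step 9 (the new step).**
- Risks: the creosol phenoxyl radical can couple at its free ortho position instead of going on to 15. Compound 15 can oligomerise before it meets 16. Traces of water or unreacted 14 can protodesilylate 16 back to 11.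
- Fallback (known chemistry): it sets out from 14 and 11 and comes back at 18.
- Creosol 14 is acylated (pivaloyl chloride, Et3N, CH2Cl2) to 2-methoxy-4-methylphenyl 2,2-dimethylpropanoate F1.
- The deactivated ring of this ester allows Wohl–Ziegler bromination (NBS, AIBN, PhCF3, reflux) to 4-(bromomethyl)-2-methoxyphenyl 2,2-dimethylpropanoate F2.
- Compound 11 is converted with LiN(iPr)2 (2.2 equiv, THF/DMPU, −78 °C) into the dilithium enediolate F3.
- The enediolate is alkylated by the bromide anti to the C4 side chain to give the doubly protected (3S,4S)-lactone F4.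
- NaOMe in MeOH followed by dilute HCl removes the pivalate and the aryl silyl ether and gives 18.

**Step 5.**
- Risks: the enantioselectivity for an arylmethyl substituent can fall below that for 3-aryl substrates. The peracid can also attack the electron-rich arene.
- Fallback: it sets out from 7 and comes back at 9, replacing catalyst control by auxiliary control of the same ring expansion.
- Compound 7 is ketalised with anti-pentane-2,4-diol (pyridinium tosylate, toluene, water removal) to the spiroketal F5. The diol enantiomer used is the one that leads to the R lactone.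
- mCPBA with SnCl4 in CH2Cl2 at −78 °C opens one diastereotopic C–O bond and triggers the diastereoselective C-to-O shift. Aqueous work-up then releases 9 and the diol.

**Step 4.**
- Risks: electron transfer during zinc insertion can open the (3-oxocyclobutyl)methyl radical to a pent-4-en-2-one enolate. Oxidative addition into the electron-rich chloride can also be slow.
- Fallback: it sets out from 4 and comes back at 7, building the four-membered ring on the side chain instead of coupling a preformed ring.
- Kumada allylation of 4 (CH2=CHCH2MgBr, NiCl2(dppp) with dppp = Ph2P(CH2)3PPh2, THF) gives tert-butyl(2,6-dimethoxy-4-prop-2-enylphenoxy)dimethylsilane F6.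
- Dichloroketene cycloaddition (Cl3CCOCl, Zn, Et2O) gives racemic 2,2-dichloro-3-(arylmethyl)cyclobutan-1-one F7.
- Zn in AcOH removes both chlorines to give 7.

Further compounds
F1 | step 9 | 2-methoxy-4-methylphenyl 2,2-dimethylpropanoate | COc1cc(C)ccc1OC(=O)C(C)(C)C
F2 | step 9 | 4-(bromomethyl)-2-methoxyphenyl 2,2-dimethylpropanoate | COc1cc(CBr)ccc1OC(=O)C(C)(C)C
F3 | step 9 | dilithium (4S)-4-{[4-(tert-butyldimethylsilyloxy)-3,5-dimethoxyphenyl]methyl}-4,5-dihydrofuran-2,3-diolate | [Li+].[Li+].[O-]C1=C([O-])[C@@H](Cc2cc(OC)c(O[Si](C)(C)C(C)(C)C)c(OC)c2)CO1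
F4 | step 9 | 4-{[(3S,4S)-4-{[4-(tert-butyldimethylsilyloxy)-3,5-dimethoxyphenyl]methyl}-3-hydroxy-2-oxooxolan-3-yl]methyl}-2-methoxyphenyl 2,2-dimethylpropanoate | COc1cc(C[C@@]2(O)C(=O)OC[C@@H]2Cc2cc(OC)c(O[Si](C)(C)C(C)(C)C)c(OC)c2)ccc1OC(=O)C(C)(C)C
F5 | step 5 | spiroketal of 7 with anti-pentane-2,4-diol (one enantiomer; the SMILES omits the configuration of the diol) | CC1CC(C)OC2(CC(Cc3cc(OC)c(O[Si](C)(C)C(C)(C)C)c(OC)c3)C2)O1
F6 | step 4 | tert-butyl(2,6-dimethoxy-4-prop-2-enylphenoxy)dimethylsilane | C=CCc1cc(OC)c(O[Si](C)(C)C(C)(C)C)c(OC)c1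
F7 | step 4 | 2,2-dichloro-3-{[4-(tert-butyldimethylsilyloxy)-3,5-dimethoxyphenyl]methyl}cyclobutan-1-one (racemic) | O=C1CC(Cc2cc(OC)c(O[Si](C)(C)C(C)(C)C)c(OC)c2)C1(Cl)Cl
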